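The route rests on reading the diarylalkyne at C6 of the central benzene (ring A) as a diaryl ketone plus one carbon. The sp carbon on C6 is the old carbonyl carbon, and the sp carbon on the 4-hydroxyphenyl ring (ring C) comes from (trimethylsilyl)diazomethane. The Colvin rearrangement inserts that carbon and shifts an aryl group onto it in one operation, so the crowded C6 site, flanked by C1 and C5, is filled by Grignard addition and never by cross-coupling. The precursor is a benzophenone whose ring A carries bromine at C1, the MOM-protected resorcinol ring (ring B) at C2 and CH2OTBS at C5; the bromine later delivers the methide carbon.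

Key step: step 7

Numbering: ring A is numbered as in the target (C1 methide carbon, bromine in the intermediates; C2 ring B; C5 CH2O group; C6 alkyne).

Assumption: the target is taken to be isolable as the open p-quinone methide drawn, so the acid equilibration in the last step is assumed to end at this form.

Design notes:
- All phenols are carried as MOM ethers and the benzylic alcohol as a TBS ether, so one mild protic acid step unmasks everything at the end and no Lewis-acid ether cleavage is needed next to the benzylic alcohol and the alkyne.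
- The C6 carbon is introduced by magnesiation while the C5 substituent is still an ester, because only then is the C6–H acidic enough for a magnesium amide.
- Compounds 10, 11 and 12 are racemic at one carbon, which becomes sp2 in step 6. The target has no stereocentre.

Step 1
Reactants: 1 4-bromobenzene-1,3-diol
Product: 2 1-bromo-2,4-bis(methoxymethoxy)benzene
Conditions: MOMCl (2.5 equiv), iPr2NEt, CH2Cl2, 0 °C to rt
Reagents that add atoms: chloromethyl methyl ether, COCCl
Why: O-alkylation of both phenols by the α-chloro ether (MOM acetal formation) should be clean, and the acetals survive every organometallic step and leave in the final acid step.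

Step 2
Reactants: 2 1-bromo-2,4-bis(methoxymethoxy)benzene; 3 methyl 3-bromo-4-iodobenzoate
Product: 6 methyl 3-bromo-4-[2,4-bis(methoxymethoxy)phenyl]benzoate, via aryllithium 4 (not isolated), via arylzinc chloride 5 (not isolated)
Conditions: 2, n-BuLi, THF, −78 °C; ZnCl2, −78 °C to rt; then 3, Pd(PPh3)4 (3 mol %), THF, rt to 45 °C
Reagents that add atoms: none
Why: Negishi coupling, in which bromine–lithium exchange and transmetalation give an ester-tolerant arylzinc and the zerovalent palladium catalyst inserts into the C–I bond para to the ester well before the hindered C–Br bond.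

Step 3
Reactants: 6 methyl 3-bromo-4-[2,4-bis(methoxymethoxy)phenyl]benzoate; 7 4-(methoxymethoxy)benzaldehyde
Product: 10 rac-4-bromo-5-[2,4-bis(methoxymethoxy)phenyl]-3-[4-(methoxymethoxy)phenyl]-2-benzofuran-1(3H)-one, via arylmagnesium chloride 8 (not isolated), via chloromagnesium alkoxide 9 (not isolated)
Conditions: TMPMgCl·LiCl (1.2 equiv), THF, −20 to 0 °C; then 7, −20 °C to rt; aq NH4Cl
Reagents that add atoms: none
Why: Directed magnesiation with the Knochel–Hauser base should remove the one C–H flanked by ester and bromine, the Grignard reagent adds to the aldehyde and the alkoxide lactonises onto the neighbouring ester to the phthalide, whose C3 stereocentre forms racemic and is erased in step 6.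

Step 4
Reactants: 10 rac-4-bromo-5-[2,4-bis(methoxymethoxy)phenyl]-3-[4-(methoxymethoxy)phenyl]-2-benzofuran-1(3H)-one
Product: 11 rac-{3-bromo-4-[2,4-bis(methoxymethoxy)phenyl]-2-{hydroxy[4-(methoxymethoxy)phenyl]methyl}phenyl}methanol
Conditions: LiBH4, THF, 0 °C to rt; aq NaHCO3 work-up
Reagents that add atoms: none
Why: Hydride reduction of the lactone to the diol should leave the aryl bromide and the acetals untouched, and the non-acidic work-up avoids closure of the diol to a cyclic ether.

Step 5
Reactants: 11 rac-{3-bromo-4-[2,4-bis(methoxymethoxy)phenyl]-2-{hydroxy[4-(methoxymethoxy)phenyl]methyl}phenyl}methanol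
Product: 12 rac-[2-bromo-3-[2,4-bis(methoxymethoxy)phenyl]-6-{[(tert-butyldimethylsilyl)oxy]methyl}phenyl][4-(methoxymethoxy)phenyl]methanol
Conditions: TBSCl (1.05 equiv), imidazole, CH2Cl2, 0 °C
Reagents that add atoms: tert-butyldimethylsilyl chloride, CC(C)(C)[Si](C)(C)Cl
Why: Selective silylation should take the primary benzylic hydroxyl only, because the secondary diaryl carbinol sits between two ortho substituents.

Step 6
Reactants: 12 rac-[2-bromo-3-[2,4-bis(methoxymethoxy)phenyl]-6-{[(tert-butyldimethylsilyl)oxy]methyl}phenyl][4-(methoxymethoxy)phenyl]methanol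
Product: 13 [2-bromo-3-[2,4-bis(methoxymethoxy)phenyl]-6-{[(tert-butyldimethylsilyl)oxy]methyl}phenyl][4-(methoxymethoxy)phenyl]methanone
Conditions: Dess–Martin periodinane, NaHCO3, CH2Cl2, rt
Reagents that add atoms: none
Why: Dess–Martin oxidation handles hindered secondary benzylic alcohols, and the bicarbonate buffer protects the acetals and the silyl ether.

Step 7
Reactants: 13 [2-bromo-3-[2,4-bis(methoxymethoxy)phenyl]-6-{[(tert-butyldimethylsilyl)oxy]methyl}phenyl][4-(methoxymethoxy)phenyl]methanone; 14 (trimethylsilyl)diazomethane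
Product: 18 2-bromo-1-[2,4-bis(methoxymethoxy)phenyl]-4-{[(tert-butyldimethylsilyl)oxy]methyl}-3-{[4-(methoxymethoxy)phenyl]ethynyl}benzene, via lithium alkoxide adduct 15 (not isolated), via diazoalkene 16 (not isolated), via alkylidene carbene 17 (not isolated)
Conditions: 14 (1.5 equiv), LiN(iPr)2 (LDA, 1.4 equiv), THF, −78 °C; then 13, −78 °C to rt, 45 °C if needed
Reagents that add atoms: (trimethylsilyl)diazomethane, C[Si](C)(C)C=[N+]=[N-]
Why: The lithium salt of 14 adds to the ketone to give the β-silyl alkoxide 15, Peterson elimination of lithium trimethylsilanolate gives the diazoalkene 16, loss of N2 leaves the diarylvinylidene 17, and a 1,2-aryl shift (Fritsch–Buttenberg–Wiechell) forms the alkyne, creating the bond from the old carbonyl carbon to the inserted carbon and a new aryl–C(sp) bond. This is the Colvin rearrangement, and its closest known use is the conversion of benzophenones into diarylalkynes. No ring is closed and no stereocentre is formed. Migration of either aryl group leads to the same alkyne, so the shift poses no regiochemical question. The step needs chemoselective attack at the carbonyl, which should hold because the diazo-stabilised anion neither exchanges with the aryl bromide nor attacks the acetals or the silyl ether, and the amide base is consumed before 13 is added. Aryl migration in a diarylvinylidene is expected to outrun C–H insertion into the neighbouring CH2OSi group.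

Step 8
Reactants: 19 4,4'-dihydroxybenzophenone
Product: 20 4,4'-bis(methoxymethoxy)benzophenone
Conditions: MOMCl (2.5 equiv), iPr2NEt, CH2Cl2/DMF, 0 °C to rt
Reagents that add atoms: chloromethyl methyl ether, COCCl
Why: Standard MOM acetal formation on two unhindered phenols.

Step 9
Reactants: 18 2-bromo-1-[2,4-bis(methoxymethoxy)phenyl]-4-{[(tert-butyldimethylsilyl)oxy]methyl}-3-{[4-(methoxymethoxy)phenyl]ethynyl}benzene; 20 4,4'-bis(methoxymethoxy)benzophenone
Product: 22 {2-[2,4-bis(methoxymethoxy)phenyl]-5-{[(tert-butyldimethylsilyl)oxy]methyl}-6-{[4-(methoxymethoxy)phenyl]ethynyl}phenyl}bis[4-(methoxymethoxy)phenyl]methanol, via aryllithium 21 (not isolated)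
Conditions: 18, t-BuLi (2.0 equiv), THF, −78 °C; then 20, −78 °C to rt; aq NH4Cl
Reagents that add atoms: none
Why: Bromine–lithium exchange is fast at −78 °C (the second equivalent of t-BuLi destroys the tert-butyl bromide), and 1,2-addition of the aryllithium to the non-enolisable diaryl ketone should build the triaryl carbinol.

Step 10
Reactants: 22 {2-[2,4-bis(methoxymethoxy)phenyl]-5-{[(tert-butyldimethylsilyl)oxy]methyl}-6-{[4-(methoxymethoxy)phenyl]ethynyl}phenyl}bis[4-(methoxymethoxy)phenyl]methanol
Product: 24 Selaginellin F, 4-{[2-(2,4-dihydroxyphenyl)-5-(hydroxymethyl)-6-[(4-hydroxyphenyl)ethynyl]phenyl](4-hydroxyphenyl)methylidene}cyclohexa-2,5-dien-1-one, via deprotected triaryl carbinol 23 (not isolated)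
Conditions: 3 M HCl (aq), MeOH/THF, 40 °C; then aq NaHCO3
Reagents that add atoms: none
Why: Acid-catalysed acetal exchange should remove the five MOM groups (methanol traps the formaldehyde unit), the silyl ether is cleaved by the same acid, and the bis(4-hydroxyphenyl) carbinol ionises and loses water to the p-quinone methide (fuchsone-type dehydration).

Compound list
1 | 4-bromobenzene-1,3-diol (4-bromoresorcinol) | Oc1ccc(Br)c(O)c1 | starting material
2 | 1-bromo-2,4-bis(methoxymethoxy)benzene | COCOc1ccc(Br)c(OCOC)c1 | intermediate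
3 | methyl 3-bromo-4-iodobenzoate | COC(=O)c1ccc(I)c(Br)c1 | starting material
4 | [2,4-bis(methoxymethoxy)phenyl]lithium | [Li]c1ccc(OCOC)cc1OCOC | intermediate (not isolated)
5 | [2,4-bis(methoxymethoxy)phenyl]zinc chloride | Cl[Zn]c1ccc(OCOC)cc1OCOC | intermediate (not isolated)
6 | methyl 3-bromo-4-[2,4-bis(methoxymethoxy)phenyl]benzoate | COC(=O)c1ccc(-c2ccc(OCOC)cc2OCOC)c(Br)c1 | intermediate
7 | 4-(methoxymethoxy)benzaldehyde | COCOc1ccc(C=O)cc1 | starting material
8 | {2-bromo-3-[2,4-bis(methoxymethoxy)phenyl]-6-(methoxycarbonyl)phenyl}magnesium chloride | COC(=O)c1ccc(-c2ccc(OCOC)cc2OCOC)c(Br)c1[Mg]Cl | intermediate (not isolated)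
9 | chloromagnesium alkoxide of methyl 3-bromo-4-[2,4-bis(methoxymethoxy)phenyl]-2-{hydroxy[4-(methoxymethoxy)phenyl]methyl}benzoate (racemic) | COC(=O)c1ccc(-c2ccc(OCOC)cc2OCOC)c(Br)c1C(O[Mg]Cl)c1ccc(OCOC)cc1 | intermediate (not isolated)
10 | rac-4-bromo-5-[2,4-bis(methoxymethoxy)phenyl]-3-[4-(methoxymethoxy)phenyl]-2-benzofuran-1(3H)-one | O=C1OC(c2ccc(OCOC)cc2)c2c(Br)c(-c3ccc(OCOC)cc3OCOC)ccc12 | intermediate
11 | rac-{3-bromo-4-[2,4-bis(methoxymethoxy)phenyl]-2-{hydroxy[4-(methoxymethoxy)phenyl]methyl}phenyl}methanol | OCc1ccc(-c2ccc(OCOC)cc2OCOC)c(Br)c1C(O)c1ccc(OCOC)cc1 | intermediate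
12 | rac-[2-bromo-3-[2,4-bis(methoxymethoxy)phenyl]-6-{[(tert-butyldimethylsilyl)oxy]methyl}phenyl][4-(methoxymethoxy)phenyl]methanol | CC(C)(C)[Si](C)(C)OCc1ccc(-c2ccc(OCOC)cc2OCOC)c(Br)c1C(O)c1ccc(OCOC)cc1 | intermediate
13 | [2-bromo-3-[2,4-bis(methoxymethoxy)phenyl]-6-{[(tert-butyldimethylsilyl)oxy]methyl}phenyl][4-(methoxymethoxy)phenyl]methanone | CC(C)(C)[Si](C)(C)OCc1ccc(-c2ccc(OCOC)cc2OCOC)c(Br)c1C(=O)c1ccc(OCOC)cc1 | intermediate
14 | (trimethylsilyl)diazomethane | C[Si](C)(C)C=[N+]=[N-] | starting material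
15 | lithium alkoxide from addition of lithiated 14 to the carbonyl of 13 (racemic) | CC(C)(C)[Si](C)(C)OCc1ccc(-c2ccc(OCOC)cc2OCOC)c(Br)c1C(O[Li])(c1ccc(OCOC)cc1)C(=[N+]=[N-])[Si](C)(C)C | intermediate (not isolated)
16 | 1-diazo-2,2-diarylethene derived from 15 by loss of lithium trimethylsilanolate | CC(C)(C)[Si](C)(C)OCc1ccc(-c2ccc(OCOC)cc2OCOC)c(Br)c1C(=C=[N+]=[N-])c1ccc(OCOC)cc1 | intermediate (not isolated)
17 | 2,2-diarylvinylidene (alkylidene carbene) derived from 16 by loss of N2 | CC(C)(C)[Si](C)(C)OCc1ccc(-c2ccc(OCOC)cc2OCOC)c(Br)c1C(=[C])c1ccc(OCOC)cc1 | intermediate (not isolated)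
18 | 2-bromo-1-[2,4-bis(methoxymethoxy)phenyl]-4-{[(tert-butyldimethylsilyl)oxy]methyl}-3-{[4-(methoxymethoxy)phenyl]ethynyl}benzene | CC(C)(C)[Si](C)(C)OCc1ccc(-c2ccc(OCOC)cc2OCOC)c(Br)c1C#Cc1ccc(OCOC)cc1 | intermediate
19 | 4,4'-dihydroxybenzophenone | O=C(c1ccc(O)cc1)c1ccc(O)cc1 | starting material
20 | 4,4'-bis(methoxymethoxy)benzophenone | COCOc1ccc(cc1)C(=O)c1ccc(OCOC)cc1 | intermediate
21 | aryllithium from 18 (lithium in place of bromine at C1 of ring A) | CC(C)(C)[Si](C)(C)OCc1ccc(-c2ccc(OCOC)cc2OCOC)c([Li])c1C#Cc1ccc(OCOC)cc1 | intermediate (not isolated)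
22 | {2-[2,4-bis(methoxymethoxy)phenyl]-5-{[(tert-butyldimethylsilyl)oxy]methyl}-6-{[4-(methoxymethoxy)phenyl]ethynyl}phenyl}bis[4-(methoxymethoxy)phenyl]methanol | CC(C)(C)[Si](C)(C)OCc1ccc(-c2ccc(OCOC)cc2OCOC)c(C(O)(c2ccc(OCOC)cc2)c2ccc(OCOC)cc2)c1C#Cc1ccc(OCOC)cc1 | intermediate
23 | {2-(2,4-dihydroxyphenyl)-5-(hydroxymethyl)-6-[(4-hydroxyphenyl)ethynyl]phenyl}bis(4-hydroxyphenyl)methanol | OCc1ccc(-c2ccc(O)cc2O)c(C(O)(c2ccc(O)cc2)c2ccc(O)cc2)c1C#Cc1ccc(O)cc1 | intermediate (not isolated)
24 | Selaginellin F, 4-{[2-(2,4-dihydroxyphenyl)-5-(hydroxymethyl)-6-[(4-hydroxyphenyl)ethynyl]phenyl](4-hydroxyphenyl)methylidene}cyclohexa-2,5-dien-1-one (no stereocentre) | O=C1C=CC(=C(c2ccc(O)cc2)c2c(-c3ccc(O)cc3O)ccc(CO)c2C#Cc2ccc(O)cc2)C=C1 | target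

Total step count: 10 steps.
Longest linear sequence: 9 steps (steps 1 to 7, then 9 and 10, counted from 1); step 8 is a one-step side branch.

Steps most likely to fail

Step 7. The diazo anion may fail to reach the carbonyl carbon, which is shielded by two ortho substituents, or the vinylidene may insert into the neighbouring benzylic C–H bond instead of rearranging. The fallback sets out from 6 and returns at 18, bringing the alkyne in whole by cross-coupling at an iodide. Magnesiation of 6 as in step 3 and a quench with iodine should give methyl 3-bromo-2-iodo-4-[2,4-bis(methoxymethoxy)phenyl]benzoate F1. Reduction with iBu2AlH (CH2Cl2, −78 to 0 °C) should give {3-bromo-2-iodo-4-[2,4-bis(methoxymethoxy)phenyl]phenyl}methanol F2. TBSCl and imidazole should give tert-butyl({3-bromo-2-iodo-4-[2,4-bis(methoxymethoxy)phenyl]phenyl}methoxy)dimethylsilane F3. The coupling partner 1-ethynyl-4-(methoxymethoxy)benzene F4 would be made from 7 with dimethyl (1-diazo-2-oxopropyl)phosphonate, K2CO3 and MeOH. Sonogashira coupling of F3 with F4 (Pd(PPh3)2Cl2, CuI, Et3N, THF, 45 °C) should take place at the C–I bond ahead of the C–Br bond and give 18.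

Step 9. The aryllithium, flanked by ring B and the alkyne, may add too slowly to the bulky, electron-rich diaryl ketone, so that protonation or decomposition of the anion on warming wins. The fallback sets out from 18 and returns at 22, building the carbinol in two additions to slimmer electrophiles. The same exchange (18 to 21) followed by aldehyde 7 should give rac-{2-[2,4-bis(methoxymethoxy)phenyl]-5-{[(tert-butyldimethylsilyl)oxy]methyl}-6-{[4-(methoxymethoxy)phenyl]ethynyl}phenyl}[4-(methoxymethoxy)phenyl]methanol F5. Dess–Martin oxidation should give the corresponding {2-[2,4-bis(methoxymethoxy)phenyl]-5-{[(tert-butyldimethylsilyl)oxy]methyl}-6-{[4-(methoxymethoxy)phenyl]ethynyl}phenyl}[4-(methoxymethoxy)phenyl]methanone F6. Addition of the unhindered [4-(methoxymethoxy)phenyl]lithium F7 (from 1-bromo-4-(methoxymethoxy)benzene and n-BuLi, THF, −78 °C) to F6 should give 22.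

Step 3. Metalation may be incomplete or may go to the wrong carbon (for example between the two acetal oxygens of ring B), and the hindered Grignard reagent may add sluggishly. The fallback sets out from 3 and returns at 10, with the C–H magnesiation done before the biaryl bond is made. In 3 the C–H between ester and bromine is more acidic and ring B is absent. TMPMgCl·LiCl followed by 7 should give rac-4-bromo-5-iodo-3-[4-(methoxymethoxy)phenyl]-2-benzofuran-1(3H)-one F8. Negishi coupling of F8 at its C–I bond with arylzinc chloride 5 (made from 2 as in step 2; Pd(PPh3)4, THF) should give 10.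

Further compounds
F1 | step 7 | methyl 3-bromo-2-iodo-4-[2,4-bis(methoxymethoxy)phenyl]benzoate | COC(=O)c1ccc(-c2ccc(OCOC)cc2OCOC)c(Br)c1I
F2 | step 7 | {3-bromo-2-iodo-4-[2,4-bis(methoxymethoxy)phenyl]phenyl}methanol | OCc1ccc(-c2ccc(OCOC)cc2OCOC)c(Br)c1I
F3 | step 7 | tert-butyl({3-bromo-2-iodo-4-[2,4-bis(methoxymethoxy)phenyl]phenyl}methoxy)dimethylsilane | CC(C)(C)[Si](C)(C)OCc1ccc(-c2ccc(OCOC)cc2OCOC)c(Br)c1I
F4 | step 7 | 1-ethynyl-4-(methoxymethoxy)benzene | COCOc1ccc(C#C)cc1
F5 | step 9 | rac-{2-[2,4-bis(methoxymethoxy)phenyl]-5-{[(tert-butyldimethylsilyl)oxy]methyl}-6-{[4-(methoxymethoxy)phenyl]ethynyl}phenyl}[4-(methoxymethoxy)phenyl]methanol | CC(C)(C)[Si](C)(C)OCc1ccc(-c2ccc(OCOC)cc2OCOC)c(C(O)c2ccc(OCOC)cc2)c1C#Cc1ccc(OCOC)cc1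
F6 | step 9 | {2-[2,4-bis(methoxymethoxy)phenyl]-5-{[(tert-butyldimethylsilyl)oxy]methyl}-6-{[4-(methoxymethoxy)phenyl]ethynyl}phenyl}[4-(methoxymethoxy)phenyl]methanone | CC(C)(C)[Si](C)(C)OCc1ccc(-c2ccc(OCOC)cc2OCOC)c(C(=O)c2ccc(OCOC)cc2)c1C#Cc1ccc(OCOC)cc1
F7 | step 9 | [4-(methoxymethoxy)phenyl]lithium | [Li]c1ccc(OCOC)cc1
F8 | step 3 | rac-4-bromo-5-iodo-3-[4-(methoxymethoxy)phenyl]-2-benzofuran-1(3H)-one | O=C1OC(c2ccc(OCOC)cc2)c2c(Br)c(I)ccc12
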